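**Plan**

1. Retrosynthetic cuts, in order: the two aryl gallate ester C(=O)–O bonds (at O7 and O4'); the pyran O1–C8a bond; the C4–C4a bond (aryllithium plus terminal epoxide); the epoxy alcohol, back to a vinyl carbinol made from the ring B aldehyde.
2. Forward: ring B aldehyde 3 → allyl ether → vinyl carbinol → erythro epoxy silyl ether 7 (both stereocentres) → union with lithiated phloroglucinol ether 2 → benzylate O3, free O7 → dearomatize ring A (step 9) → close the pyran (step 10) → rearomatize (step 11) → free O4', esterify both phenols, hydrogenolyse nine benzyl ethers.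
3. Enabling feature: the oxygens on C5, C7 and C8a of ring A are mutually meta. Oxidizing the C7 phenol at its para carbon C4a therefore gives a cross-conjugated dienone whose two β-carbons, C5 and C8a, both carry OBn and are equivalent. The C2 oxygen reaches either through a six-membered transition state and exchanges one OBn for O1 by addition–elimination.
4. Pay-off: one OBn is spent as the leaving group, the other remains as 5-OBn, and reductive loss of the C4a methoxy helper returns ring A with O7 as its only free phenol (the first gallate site), all from a symmetric phloroglucinol dibenzyl ether.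
5. Stereochemistry: C2 (R) and C3 (S) are both set in step 4 (Sharpless epoxidation run as a kinetic resolution, D-tartrate, erythro product). They are carried with retention because no bond to either carbon is broken later: the epoxide opens at CH2 and the ring closes at the aryl carbon.
6. Helpers and where they leave: C4a–OMe and the dienone oxidation level (in at step 9, out at step 11); TBS on the future O1 (out at step 10); TIPS on O7 (out at step 8); allyl on O4' (out at step 12).

Key step: step 10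

Assumption: 1, 3 and 17 are taken as purchasable; each is otherwise one or two routine steps from phloroglucinol, 3,4-dihydroxybenzaldehyde or gallic acid.

**Route**

Step 1
Reactants: 1 3,5-bis(benzyloxy)phenol
Product: 2 [3,5-bis(benzyloxy)phenoxy]tri(propan-2-yl)silane
Conditions: TIPSCl, imidazole, DMF, rt
Reagents that add atoms: triisopropylsilyl chloride, CC(C)[Si](Cl)(C(C)C)C(C)C
Why: Imidazole-promoted silylation of the only free phenol should give the silyl ether, whose bulky, non-coordinating TIPS group later keeps the lithiation away from its two ortho carbons.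

Step 2
Reactants: 3 3-(benzyloxy)-4-hydroxybenzaldehyde
Product: 4 3-(benzyloxy)-4-(prop-2-en-1-yloxy)benzaldehyde
Conditions: allyl bromide, K2CO3, DMF, rt
Reagents that add atoms: allyl bromide, C=CCBr
Why: Williamson ether synthesis on the phenoxide installs the one phenol protecting group of the route that zerovalent palladium removes, which marks O4' for the second gallate.

Step 3
Reactants: 4 3-(benzyloxy)-4-(prop-2-en-1-yloxy)benzaldehyde
Product: 5 rac-1-[3-(benzyloxy)-4-(prop-2-en-1-yloxy)phenyl]prop-2-en-1-ol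
Conditions: CH2=CHMgBr, THF, −78 to 0 °C; aqueous work-up
Reagents that add atoms: vinylmagnesium bromide, C=C[Mg]Br
Why: Grignard 1,2-addition of the vinyl nucleophile to the aldehyde should give the racemic secondary allylic alcohol that the resolution needs.

Step 4
Reactants: 5 rac-1-[3-(benzyloxy)-4-(prop-2-en-1-yloxy)phenyl]prop-2-en-1-ol
Product: 6 (R)-[3-(benzyloxy)-4-(prop-2-en-1-yloxy)phenyl][(2S)-oxiran-2-yl]methanol
Conditions: Ti(OiPr)4 (cat.), diisopropyl D-(−)-tartrate (cat.), t-BuOOH (0.6 equiv), 4 Å molecular sieves, CH2Cl2, −20 °C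
Reagents that add atoms: tert-butyl hydroperoxide, CC(C)(C)OO
Why: Sharpless asymmetric epoxidation run as a kinetic resolution: with the D-tartrate the (S)-carbinol should be epoxidized fast and only from the face that gives the erythro product, so the catalyst fixes the epoxide carbon as S and, through the enantiomer it consumes, the carbinol carbon as R, while the (R)-alcohol stays behind and is separated.

Step 5
Reactants: 6 (R)-[3-(benzyloxy)-4-(prop-2-en-1-yloxy)phenyl][(2S)-oxiran-2-yl]methanol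
Product: 7 tert-butyl{(R)-[3-(benzyloxy)-4-(prop-2-en-1-yloxy)phenyl][(2S)-oxiran-2-yl]methoxy}dimethylsilane
Conditions: TBSCl, imidazole, DMF, rt
Reagents that add atoms: tert-butyldimethylsilyl chloride, CC(C)(C)[Si](C)(C)Cl
Why: Imidazole-promoted silylation of the secondary alcohol masks the future ring oxygen through the oxidation of step 9 and provides the fluoride trigger of step 10.

Step 6
Reactants: 2 [3,5-bis(benzyloxy)phenoxy]tri(propan-2-yl)silane; 7 tert-butyl{(R)-[3-(benzyloxy)-4-(prop-2-en-1-yloxy)phenyl][(2S)-oxiran-2-yl]methoxy}dimethylsilane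
Product: 9 (1R,2S)-1-[3-(benzyloxy)-4-(prop-2-en-1-yloxy)phenyl]-3-{2,6-bis(benzyloxy)-4-[(triisopropylsilyl)oxy]phenyl}-1-[(tert-butyldimethylsilyl)oxy]propan-2-ol, via aryllithium 8 (not isolated)
Conditions: 2, n-BuLi, THF, 0 °C; then 7, BF3·OEt2, −78 °C; aqueous work-up
Reagents that add atoms: none
Why: Directed ortho-metalation between the two benzyloxy groups (the TIPS ether shields the other two ring carbons) followed by BF3-promoted SN2 opening of the epoxide at its CH2 terminus should join ring A to C4 without touching either stereocentre.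

Step 7
Reactants: 9 (1R,2S)-1-[3-(benzyloxy)-4-(prop-2-en-1-yloxy)phenyl]-3-{2,6-bis(benzyloxy)-4-[(triisopropylsilyl)oxy]phenyl}-1-[(tert-butyldimethylsilyl)oxy]propan-2-ol
Product: 10 {4-[(2S,3R)-2-(benzyloxy)-3-[3-(benzyloxy)-4-(prop-2-en-1-yloxy)phenyl]-3-[(tert-butyldimethylsilyl)oxy]propyl]-3,5-bis(benzyloxy)phenoxy}tri(propan-2-yl)silane
Conditions: 2-benzyloxy-1-methylpyridinium triflate, MgO, PhCF3, 85 °C
Reagents that add atoms: 2-benzyloxy-1-methylpyridinium triflate, C[n+]1ccccc1OCc1ccccc1.[O-]S(=O)(=O)C(F)(F)F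
Why: Benzyl transfer from the pyridinium salt under neutral conditions (MgO as acid scavenger) should etherify the secondary alcohol without the 1,2-silyl migration that an alkoxide would invite.

Step 8
Reactants: 10 {4-[(2S,3R)-2-(benzyloxy)-3-[3-(benzyloxy)-4-(prop-2-en-1-yloxy)phenyl]-3-[(tert-butyldimethylsilyl)oxy]propyl]-3,5-bis(benzyloxy)phenoxy}tri(propan-2-yl)silane
Product: 11 4-[(2S,3R)-2-(benzyloxy)-3-[3-(benzyloxy)-4-(prop-2-en-1-yloxy)phenyl]-3-[(tert-butyldimethylsilyl)oxy]propyl]-3,5-bis(benzyloxy)phenol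
Conditions: Bu4NF (1.05 equiv), THF, 0 °C; AcOH quench
Reagents that add atoms: none
Why: Fluoride desilylation is much faster at an aryl–O–Si bond than at a hindered secondary alkyl TBS ether, so one equivalent at 0 °C should free only the ring A phenol.

Step 9
Reactants: 11 4-[(2S,3R)-2-(benzyloxy)-3-[3-(benzyloxy)-4-(prop-2-en-1-yloxy)phenyl]-3-[(tert-butyldimethylsilyl)oxy]propyl]-3,5-bis(benzyloxy)phenol
Product: 12 4-[(2S,3R)-2-(benzyloxy)-3-[3-(benzyloxy)-4-(prop-2-en-1-yloxy)phenyl]-3-[(tert-butyldimethylsilyl)oxy]propyl]-3,5-bis(benzyloxy)-4-methoxycyclohexa-2,5-dien-1-one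
Conditions: PhI(OAc)2, MeOH, 0 °C
Reagents that add atoms: methanol, CO
Why: Oxidative dearomatization of a para-alkyl phenol with a hypervalent iodine diacetate in methanol: the phenoxonium-type intermediate should be captured at C4a, the carbon para to the phenol and flanked by both donor benzyloxy groups, to give the symmetric p-quinol methyl ether, while the silylated C2 oxygen cannot compete for C4a.

Step 10
Reactants: 12 4-[(2S,3R)-2-(benzyloxy)-3-[3-(benzyloxy)-4-(prop-2-en-1-yloxy)phenyl]-3-[(tert-butyldimethylsilyl)oxy]propyl]-3,5-bis(benzyloxy)-4-methoxycyclohexa-2,5-dien-1-one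
Product: 14 (2R,3S)-3,5-bis(benzyloxy)-2-[3-(benzyloxy)-4-(prop-2-en-1-yloxy)phenyl]-4a-methoxy-2,3,4,4a-tetrahydro-7H-chromen-7-one, via benzylic alkoxide 13 (not isolated)
Conditions: Bu4NF, 4 Å molecular sieves, THF, 0 °C to rt, high dilution; AcOH quench
Reagents that add atoms: none
Why: Proposed new method: fluoride cleaves the O–Si bond at C2, and the secondary alkoxide 13 adds to C8a, one of the two β-carbons of the cross-conjugated 3,5-bis(benzyloxy)dienone; the enolate re-forms the enone by expelling benzyl oxide from the same carbon, so O1 replaces OBn at C8a by addition–elimination. The closest known reaction type is the alkoxy exchange of vinylogous esters (β-alkoxy enones) by alcohols or alkoxides, used here within one molecule on a p-quinol ether. The pyran closes in a 6-exo-trig mode: the new ring is O1–C2–C3–C4–C4a–C8a and the attacked C8=C8a bond has C8 outside it. No bond to C2 or C3 is made or broken, so both keep the configuration from step 4; the only new stereocentre, C4a, may form as either epimer because it becomes trigonal again in step 11. The step needs the alkoxide to attack a β-carbon of its own dienone faster than outside nucleophiles do, and to lose benzyl oxide and not itself from the adduct: C5 and C8a are equivalent and lead to the same chroman, the five-atom tether allows only the six-membered closure (C4a is quaternary and attack at C7 would give a bridged ring), high dilution disfavours intermolecular addition, and the expelled benzyl oxide can return only intermolecularly. Ring A is then left with exactly the wanted pattern: O1 on C8a, benzyl on O5, and the C7 carbonyl that becomes the free phenol.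

Step 11
Reactants: 14 (2R,3S)-3,5-bis(benzyloxy)-2-[3-(benzyloxy)-4-(prop-2-en-1-yloxy)phenyl]-4a-methoxy-2,3,4,4a-tetrahydro-7H-chromen-7-one
Product: 15 (2R,3S)-3,5-bis(benzyloxy)-2-[3-(benzyloxy)-4-(prop-2-en-1-yloxy)phenyl]-3,4-dihydro-2H-chromen-7-ol
Conditions: Zn dust, AcOH, THF, rt
Reagents that add atoms: none
Why: Dissolving-metal reduction of a p-quinol ether: two-electron transfer to the protonated dienone followed by loss of methoxide from C4a should restore the aromatic ring and leave O7 as the only free phenol, both C4a epimers converging.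

Step 12
Reactants: 15 (2R,3S)-3,5-bis(benzyloxy)-2-[3-(benzyloxy)-4-(prop-2-en-1-yloxy)phenyl]-3,4-dihydro-2H-chromen-7-ol
Product: 16 (2R,3S)-3,5-bis(benzyloxy)-2-[3-(benzyloxy)-4-hydroxyphenyl]-3,4-dihydro-2H-chromen-7-ol
Conditions: Pd(PPh3)4 (cat.), morpholine, THF, rt
Reagents that add atoms: none
Why: Tsuji–Trost deallylation: zerovalent palladium ionizes the allyl aryl ether to a π-allyl complex that morpholine captures, which should free the 4'-phenol without touching the benzyl ethers.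

Step 13
Reactants: 16 (2R,3S)-3,5-bis(benzyloxy)-2-[3-(benzyloxy)-4-hydroxyphenyl]-3,4-dihydro-2H-chromen-7-ol; 17 3,4,5-tris(benzyloxy)benzoyl chloride
Product: 18 (2R,3S)-3,5-bis(benzyloxy)-2-{3-(benzyloxy)-4-[3,4,5-tris(benzyloxy)benzoyloxy]phenyl}-3,4-dihydro-2H-chromen-7-yl 3,4,5-tris(benzyloxy)benzoate
Conditions: 17 (2.4 equiv), Et3N, DMAP (cat.), CH2Cl2, 0 °C to rt
Reagents that add atoms: none
Why: DMAP-catalysed acylation of the two phenols, the only OH groups in 16, with the acid chloride should place the gallates on O7 and O4' and nowhere else.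

Step 14
Reactants: 18 (2R,3S)-3,5-bis(benzyloxy)-2-{3-(benzyloxy)-4-[3,4,5-tris(benzyloxy)benzoyloxy]phenyl}-3,4-dihydro-2H-chromen-7-yl 3,4,5-tris(benzyloxy)benzoate
Product: 19 catechin 7,4'-di-O-gallate
Conditions: H2 (1 atm), Pd(OH)2/C, THF/MeOH, rt
Reagents that add atoms: none
Why: Hydrogenolysis of all nine benzyl ethers over palladium hydroxide on carbon in neutral solvent should release the target, since aryl esters are inert to it and the neutral medium avoids acyl migration to the neighbouring 3'-OH.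

**Compound list**

1 | 3,5-bis(benzyloxy)phenol | Oc1cc(OCc2ccccc2)cc(OCc2ccccc2)c1 | starting material
2 | [3,5-bis(benzyloxy)phenoxy]tri(propan-2-yl)silane | CC(C)[Si](Oc1cc(OCc2ccccc2)cc(OCc2ccccc2)c1)(C(C)C)C(C)C | intermediate
3 | 3-(benzyloxy)-4-hydroxybenzaldehyde | O=Cc1ccc(O)c(OCc2ccccc2)c1 | starting material
4 | 3-(benzyloxy)-4-(prop-2-en-1-yloxy)benzaldehyde | O=Cc1ccc(OCC=C)c(OCc2ccccc2)c1 | intermediate
5 | rac-1-[3-(benzyloxy)-4-(prop-2-en-1-yloxy)phenyl]prop-2-en-1-ol | C=CC(O)c1ccc(OCC=C)c(OCc2ccccc2)c1 | intermediate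
6 | (R)-[3-(benzyloxy)-4-(prop-2-en-1-yloxy)phenyl][(2S)-oxiran-2-yl]methanol (erythro) | O[C@H](c1ccc(OCC=C)c(OCc2ccccc2)c1)[C@@H]1CO1 | intermediate
7 | tert-butyl{(R)-[3-(benzyloxy)-4-(prop-2-en-1-yloxy)phenyl][(2S)-oxiran-2-yl]methoxy}dimethylsilane | CC(C)(C)[Si](C)(C)O[C@H](c1ccc(OCC=C)c(OCc2ccccc2)c1)[C@@H]1CO1 | intermediate
8 | 2,6-bis(benzyloxy)-4-[(triisopropylsilyl)oxy]phenyllithium | [Li]c1c(OCc2ccccc2)cc(O[Si](C(C)C)(C(C)C)C(C)C)cc1OCc1ccccc1 | intermediate (not isolated)
9 | (1R,2S)-1-[3-(benzyloxy)-4-(prop-2-en-1-yloxy)phenyl]-3-{2,6-bis(benzyloxy)-4-[(triisopropylsilyl)oxy]phenyl}-1-[(tert-butyldimethylsilyl)oxy]propan-2-ol | CC(C)[Si](Oc1cc(OCc2ccccc2)c(C[C@H](O)[C@H](O[Si](C)(C)C(C)(C)C)c2ccc(OCC=C)c(OCc3ccccc3)c2)c(OCc2ccccc2)c1)(C(C)C)C(C)C | intermediate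
10 | {4-[(2S,3R)-2-(benzyloxy)-3-[3-(benzyloxy)-4-(prop-2-en-1-yloxy)phenyl]-3-[(tert-butyldimethylsilyl)oxy]propyl]-3,5-bis(benzyloxy)phenoxy}tri(propan-2-yl)silane | CC(C)[Si](Oc1cc(OCc2ccccc2)c(C[C@H](OCc2ccccc2)[C@H](O[Si](C)(C)C(C)(C)C)c2ccc(OCC=C)c(OCc3ccccc3)c2)c(OCc2ccccc2)c1)(C(C)C)C(C)C | intermediate
11 | 4-[(2S,3R)-2-(benzyloxy)-3-[3-(benzyloxy)-4-(prop-2-en-1-yloxy)phenyl]-3-[(tert-butyldimethylsilyl)oxy]propyl]-3,5-bis(benzyloxy)phenol | Oc1cc(OCc2ccccc2)c(C[C@H](OCc2ccccc2)[C@H](O[Si](C)(C)C(C)(C)C)c2ccc(OCC=C)c(OCc3ccccc3)c2)c(OCc2ccccc2)c1 | intermediate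
12 | 4-[(2S,3R)-2-(benzyloxy)-3-[3-(benzyloxy)-4-(prop-2-en-1-yloxy)phenyl]-3-[(tert-butyldimethylsilyl)oxy]propyl]-3,5-bis(benzyloxy)-4-methoxycyclohexa-2,5-dien-1-one | O=C1C=C(OCc2ccccc2)C(OC)(C[C@H](OCc2ccccc2)[C@H](O[Si](C)(C)C(C)(C)C)c2ccc(OCC=C)c(OCc3ccccc3)c2)C(OCc2ccccc2)=C1 | intermediate
13 | tetrabutylammonium benzylic alkoxide of desilylated 12 | O=C1C=C(OCc2ccccc2)C(OC)(C[C@H](OCc2ccccc2)[C@H]([O-])c2ccc(OCC=C)c(OCc3ccccc3)c2)C(OCc2ccccc2)=C1.CCCC[N+](CCCC)(CCCC)CCCC | intermediate (not isolated)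
14 | (2R,3S)-3,5-bis(benzyloxy)-2-[3-(benzyloxy)-4-(prop-2-en-1-yloxy)phenyl]-4a-methoxy-2,3,4,4a-tetrahydro-7H-chromen-7-one (either C4a epimer) | O=C1C=C2O[C@H](c3ccc(OCC=C)c(OCc4ccccc4)c3)[C@@H](OCc3ccccc3)CC2(OC)C(OCc2ccccc2)=C1 | intermediate
15 | (2R,3S)-3,5-bis(benzyloxy)-2-[3-(benzyloxy)-4-(prop-2-en-1-yloxy)phenyl]-3,4-dihydro-2H-chromen-7-ol | Oc1cc(OCc2ccccc2)c2c(c1)O[C@H](c1ccc(OCC=C)c(OCc3ccccc3)c1)[C@@H](OCc1ccccc1)C2 | intermediate
16 | (2R,3S)-3,5-bis(benzyloxy)-2-[3-(benzyloxy)-4-hydroxyphenyl]-3,4-dihydro-2H-chromen-7-ol | Oc1cc(OCc2ccccc2)c2c(c1)O[C@H](c1ccc(O)c(OCc3ccccc3)c1)[C@@H](OCc1ccccc1)C2 | intermediate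
17 | 3,4,5-tris(benzyloxy)benzoyl chloride | O=C(Cl)c1cc(OCc2ccccc2)c(OCc2ccccc2)c(OCc2ccccc2)c1 | starting material
18 | (2R,3S)-3,5-bis(benzyloxy)-2-{3-(benzyloxy)-4-[3,4,5-tris(benzyloxy)benzoyloxy]phenyl}-3,4-dihydro-2H-chromen-7-yl 3,4,5-tris(benzyloxy)benzoate | O=C(Oc1cc(OCc2ccccc2)c2c(c1)O[C@H](c1ccc(OC(=O)c3cc(OCc4ccccc4)c(OCc4ccccc4)c(OCc4ccccc4)c3)c(OCc3ccccc3)c1)[C@@H](OCc1ccccc1)C2)c1cc(OCc2ccccc2)c(OCc2ccccc2)c(OCc2ccccc2)c1 | intermediate
19 | catechin 7,4'-di-O-gallate, (2R,3S) | O=C(Oc1cc(O)c2c(c1)O[C@H](c1ccc(OC(=O)c3cc(O)c(O)c(O)c3)c(O)c1)[C@@H](O)C2)c1cc(O)c(O)c(O)c1 | target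

**Count and risks**

Total steps: 14. Longest linear sequence: 13 (steps 2 to 14, from aldehyde 3).

Steps most likely to fail:

1. Step 10. The addition–elimination may be slow at a hindered β-carbon that two alkoxy donors make electron-rich, so that hydrolysis of the vinylogous ester by hydroxide in the fluoride reagent, or intermolecular exchange, overtakes ring closure. The fallback closes the same O1–C8a bond by nucleophilic aromatic substitution, a known way to close this ring, and needs no dearomatization. It sets out from epoxide 7. Ring A is brought in as [3-(benzyloxy)-5-fluorophenoxy]tri(propan-2-yl)silane F1 made with TIPSCl and imidazole from purchasable 3-(benzyloxy)-5-fluorophenol. n-BuLi at −78 °C should lithiate F1 between fluorine and OBn, and BF3·OEt2-promoted opening of 7 should then give (1R,2S)-1-[3-(benzyloxy)-4-(prop-2-en-1-yloxy)phenyl]-3-{2-(benzyloxy)-6-fluoro-4-[(triisopropylsilyl)oxy]phenyl}-1-[(tert-butyldimethylsilyl)oxy]propan-2-ol F2 as the fluoro alcohol. Benzylation of F2 with 2-benzyloxy-1-methylpyridinium triflate and MgO should give {4-[(2S,3R)-2-(benzyloxy)-3-[3-(benzyloxy)-4-(prop-2-en-1-yloxy)phenyl]-3-[(tert-butyldimethylsilyl)oxy]propyl]-3-(benzyloxy)-5-fluorophenoxy}tri(propan-2-yl)silane F3 as its 2-O-benzyl ether. HF·pyridine should remove only the alkyl TBS ether of F3 and give (1R,2S)-2-(benzyloxy)-1-[3-(benzyloxy)-4-(prop-2-en-1-yloxy)phenyl]-3-{2-(benzyloxy)-6-fluoro-4-[(triisopropylsilyl)oxy]phenyl}propan-1-ol F4 while the aryl TIPS ether stays. KH and 18-crown-6 in THF/DMF should convert F4 into its alkoxide, which displaces fluoride intramolecularly, with retention at C2, to give {[(2R,3S)-3,5-bis(benzyloxy)-2-[3-(benzyloxy)-4-(prop-2-en-1-yloxy)phenyl]-3,4-dihydro-2H-chromen-7-yl]oxy}tri(propan-2-yl)silane F5 as the closed chroman. Bu4NF should then free the phenol of F5 and the route is rejoined at 15.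

2. Step 9. Methanol may capture the oxidized phenol at an unsubstituted ortho carbon (C6 or C8) instead of the crowded C4a, or ring B may trap it, and the very electron-rich ring may be oxidized further. The fallback replaces the two-electron oxidation with external-nucleophile capture by an oxygen transfer that can only deliver oxygen para. It sets out from phenol 11. Singlet oxygen, generated in the flask from KHSO5 (as 2KHSO5·KHSO4·K2SO4) and NaHCO3 in aqueous MeCN, should add across C7/C4a to give 4-[(2S,3R)-2-(benzyloxy)-3-[3-(benzyloxy)-4-(prop-2-en-1-yloxy)phenyl]-3-[(tert-butyldimethylsilyl)oxy]propyl]-3,5-bis(benzyloxy)-4-hydroperoxycyclohexa-2,5-dien-1-one F6 as the para-hydroperoxide. Me2S should reduce F6 to 4-[(2S,3R)-2-(benzyloxy)-3-[3-(benzyloxy)-4-(prop-2-en-1-yloxy)phenyl]-3-[(tert-butyldimethylsilyl)oxy]propyl]-3,5-bis(benzyloxy)-4-hydroxycyclohexa-2,5-dien-1-one F7 as the p-quinol. Bu4NF in THF should desilylate F7 and close the pyran by the same addition–elimination to give (2R,3S)-3,5-bis(benzyloxy)-2-[3-(benzyloxy)-4-(prop-2-en-1-yloxy)phenyl]-4a-hydroxy-2,3,4,4a-tetrahydro-7H-chromen-7-one F8 as the 4a-hydroxy dienone. Zn dust and AcOH should then aromatize F8 by loss of water, which returns to the route at 15.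

3. Step 4. The Lewis acidic titanium alkoxide may ionize the electron-rich benzylic allylic alcohol or open the epoxy alcohol, and the rate difference between the enantiomers may be too small. The fallback separates the two tasks. It sets out from racemic 5. Acylation with vinyl acetate over immobilized Candida antarctica lipase B should consume the (R)-enantiomer as (R)-1-[3-(benzyloxy)-4-(prop-2-en-1-yloxy)phenyl]prop-2-en-1-yl acetate F10 and leave (S)-1-[3-(benzyloxy)-4-(prop-2-en-1-yloxy)phenyl]prop-2-en-1-ol F9 behind as the unreacted alcohol. The acetate F10 is separated and set aside. Hydroxyl-directed epoxidation of F9 with VO(acac)2 (cat.) and t-BuOOH, which favours the erythro epoxy alcohol of 1-substituted allyl alcohols, returns to the route at 6 after separation of the minor threo isomer.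

**Further compounds**

F1 | step 10 | [3-(benzyloxy)-5-fluorophenoxy]tri(propan-2-yl)silane | CC(C)[Si](Oc1cc(F)cc(OCc2ccccc2)c1)(C(C)C)C(C)C
F2 | step 10 | (1R,2S)-1-[3-(benzyloxy)-4-(prop-2-en-1-yloxy)phenyl]-3-{2-(benzyloxy)-6-fluoro-4-[(triisopropylsilyl)oxy]phenyl}-1-[(tert-butyldimethylsilyl)oxy]propan-2-ol | CC(C)[Si](Oc1cc(F)c(C[C@H](O)[C@H](O[Si](C)(C)C(C)(C)C)c2ccc(OCC=C)c(OCc3ccccc3)c2)c(OCc2ccccc2)c1)(C(C)C)C(C)C
F3 | step 10 | {4-[(2S,3R)-2-(benzyloxy)-3-[3-(benzyloxy)-4-(prop-2-en-1-yloxy)phenyl]-3-[(tert-butyldimethylsilyl)oxy]propyl]-3-(benzyloxy)-5-fluorophenoxy}tri(propan-2-yl)silane | CC(C)[Si](Oc1cc(F)c(C[C@H](OCc2ccccc2)[C@H](O[Si](C)(C)C(C)(C)C)c2ccc(OCC=C)c(OCc3ccccc3)c2)c(OCc2ccccc2)c1)(C(C)C)C(C)C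
F4 | step 10 | (1R,2S)-2-(benzyloxy)-1-[3-(benzyloxy)-4-(prop-2-en-1-yloxy)phenyl]-3-{2-(benzyloxy)-6-fluoro-4-[(triisopropylsilyl)oxy]phenyl}propan-1-ol | CC(C)[Si](Oc1cc(F)c(C[C@H](OCc2ccccc2)[C@H](O)c2ccc(OCC=C)c(OCc3ccccc3)c2)c(OCc2ccccc2)c1)(C(C)C)C(C)C
F5 | step 10 | {[(2R,3S)-3,5-bis(benzyloxy)-2-[3-(benzyloxy)-4-(prop-2-en-1-yloxy)phenyl]-3,4-dihydro-2H-chromen-7-yl]oxy}tri(propan-2-yl)silane | CC(C)[Si](Oc1cc(OCc2ccccc2)c2c(c1)O[C@H](c1ccc(OCC=C)c(OCc3ccccc3)c1)[C@@H](OCc1ccccc1)C2)(C(C)C)C(C)C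
F6 | step 9 | 4-[(2S,3R)-2-(benzyloxy)-3-[3-(benzyloxy)-4-(prop-2-en-1-yloxy)phenyl]-3-[(tert-butyldimethylsilyl)oxy]propyl]-3,5-bis(benzyloxy)-4-hydroperoxycyclohexa-2,5-dien-1-one | O=C1C=C(OCc2ccccc2)C(OO)(C[C@H](OCc2ccccc2)[C@H](O[Si](C)(C)C(C)(C)C)c2ccc(OCC=C)c(OCc3ccccc3)c2)C(OCc2ccccc2)=C1
F7 | step 9 | 4-[(2S,3R)-2-(benzyloxy)-3-[3-(benzyloxy)-4-(prop-2-en-1-yloxy)phenyl]-3-[(tert-butyldimethylsilyl)oxy]propyl]-3,5-bis(benzyloxy)-4-hydroxycyclohexa-2,5-dien-1-one | O=C1C=C(OCc2ccccc2)C(O)(C[C@H](OCc2ccccc2)[C@H](O[Si](C)(C)C(C)(C)C)c2ccc(OCC=C)c(OCc3ccccc3)c2)C(OCc2ccccc2)=C1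
F8 | step 9 | (2R,3S)-3,5-bis(benzyloxy)-2-[3-(benzyloxy)-4-(prop-2-en-1-yloxy)phenyl]-4a-hydroxy-2,3,4,4a-tetrahydro-7H-chromen-7-one | O=C1C=C2O[C@H](c3ccc(OCC=C)c(OCc4ccccc4)c3)[C@@H](OCc3ccccc3)CC2(O)C(OCc2ccccc2)=C1
F9 | step 4 | (S)-1-[3-(benzyloxy)-4-(prop-2-en-1-yloxy)phenyl]prop-2-en-1-ol | O[C@H](c1ccc(OCC=C)c(OCc2ccccc2)c1)C=C
F10 | step 4 | (R)-1-[3-(benzyloxy)-4-(prop-2-en-1-yloxy)phenyl]prop-2-en-1-yl acetate | CC(=O)O[C@@H](c1ccc(OCC=C)c(OCc2ccccc2)c1)C=C
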